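**Plan**

- Retrosynthesis: cut C12–C13 (sp3–sp2 coupling) to split off the iodobutenyl butenolide 7. In the decalin, cut C3–C4 of ring A, which leaves a ring B cyclohexenone with a 2-methyloxirane on C5 and a 3-oxopropyl arm on C10. Then cut C10–C1 and C10–CH3 (two enolate alkylations), which leaves (R)-carvone.
- Enabling feature: C4 is a quaternary carbon between the C3 carbinol and the C18 hydroxymethyl (a 1,3-diol), which is what an oxirane-opening radical addition to C=O produces. C5, C4, C18, C19 and ring B map onto the stereocenter, the isopropenyl group and the ring of carvone.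
- Forward order: the butenolide is closed first (steps 1–4); ring B is the carvone ring (steps 5–8); ring A is closed last, in step 9, by Cp2TiCl opening of the oxirane and 6-exo addition of the C4 radical to the C3 aldehyde. C6–OH, C11, C8–OH and C12 are then built around the C9 enone (steps 10–16), and the halves are joined in step 17.
- Stereochemistry: C5 from (R)-carvone; C10 by alkylation anti to isopropenyl; C4 and C3 in the radical ring closure; C6 by α-face oxidation of a silyl dienol ether; C9 by α-face hydroboration; C8 by α-face O2 capture; the butenolide carbinol by catalytic asymmetric alkynylation; the E-alkene by syn hydrozirconation.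

Key step: step 9

Locants used below: decalin carbons C1–C10 in labdane fashion (ring A = C1–C5 and C10; ring B = C5–C10). On C4, C18 is CH2OH (α) and C19 is CH3 (β). C8 and C10 each carry a CH3; C9 carries the chain C11, C12, C13 onward. α is the face opposite to the C10 methyl.

Assumption (step 3): the (R,R)-ligand is taken to give the S carbinol; if the first run shows the opposite sense, the (S,S)-ligand is used and nothing else changes.

**Route**

Step 1
Reactants: 1 pent-3-yn-1-ol
Product: 3 (E)-4-iodopent-3-en-1-ol, via alkenylzirconocene 2 (not isolated)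
Conditions: Cp2Zr(H)Cl (2.3 equiv), THF, 25→40 °C; then I2, 0 °C; aq. work-up
Reagents that add atoms: iodine, [I][I]
Why: Syn addition of Zr–H places zirconium on the less hindered, methyl-bearing alkyne carbon (the hydroxyl consumes the first equivalent), and iodinolysis of the C–Zr bond with retention gives the E-iodoalkene (hydrozirconation–iodination).

Step 2
Reactants: 3 (E)-4-iodopent-3-en-1-ol
Product: 4 (E)-4-iodopent-3-enal
Conditions: Dess–Martin periodinane, NaHCO3, CH2Cl2, 0 °C; used crude
Reagents that add atoms: none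
Why: Buffered periodinane oxidation stops at the aldehyde and is mild enough to keep the β,γ-alkene out of conjugation (Dess–Martin oxidation).

Step 3
Reactants: 4 (E)-4-iodopent-3-enal
Product: 5 methyl (S,E)-4-hydroxy-7-iodooct-6-en-2-ynoate
Conditions: methyl propiolate, Me2Zn, (R,R)-ProPhenol (10 mol %), Ph3PO (20 mol %), toluene, 0 °C; aq. NH4Cl
Reagents that add atoms: methyl propiolate, COC(=O)C#C
Why: The dinuclear zinc complex formed from Me2Zn and the ProPhenol ligand binds the aldehyde and the zinc acetylide MeZnC≡CCO2Me and delivers the alkynyl group to one face of the carbonyl, which sets the butenolide carbinol center as S (catalytic asymmetric alkynylation of an aldehyde).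

Step 4
Reactants: 5 methyl (S,E)-4-hydroxy-7-iodooct-6-en-2-ynoate
Product: 7 (S)-5-[(E)-3-iodobut-2-en-1-yl]-4-methylfuran-2(5H)-one, via hydroxy dienoate 6 (not isolated)
Conditions: Me2CuLi (from CuI and MeLi, 2.5 equiv), THF, −78 °C; aq. NH4Cl, then 25 °C
Reagents that add atoms: lithium dimethylcuprate, [Li+].C[Cu-]C
Why: Syn carbocupration of the ynoate puts CH3 on the β-carbon and the ester cis to the carbinol, so the Z-hydroxy enoate closes to the butenolide after protonation while the carbinol center and the iodoalkene stay untouched at −78 °C (cuprate conjugate addition–lactonization).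

Step 5
Reactants: 8 (R)-(−)-carvone
Product: 10 (5R)-2,6-dimethyl-5-(prop-1-en-2-yl)cyclohex-2-en-1-one (both C6 epimers), via lithium dienolate 9 (not isolated)
Conditions: LiN(i-Pr)2 (LDA), THF, −78 °C; MeI, −78→0 °C
Reagents that add atoms: iodomethane, CI
Why: Kinetic deprotonation at the α′-CH2 gives the cross-conjugated lithium dienolate, which is C-methylated (enolate alkylation); the new center forms as both epimers and is flattened again in step 6.

Step 6
Reactants: 10 (5R)-2,6-dimethyl-5-(prop-1-en-2-yl)cyclohex-2-en-1-one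
Product: 12 (5S,6S)-2,6-dimethyl-5-(prop-1-en-2-yl)-6-(prop-2-yn-1-yl)cyclohex-2-en-1-one, via lithium dienolate 11 (not isolated)
Conditions: LiN(i-Pr)2 (LDA), THF/DMPU, −78 °C; 3-bromoprop-1-yne, −78→0 °C
Reagents that add atoms: 3-bromoprop-1-yne, C#CCBr
Why: The fully substituted α′-enolate is alkylated on the face away from the neighbouring isopropenyl group, so the propargyl arm enters trans and the methyl ends cis to isopropenyl, which sets quaternary C10 (diastereoselective enolate alkylation).

Step 7
Reactants: 12 (5S,6S)-2,6-dimethyl-5-(prop-1-en-2-yl)-6-(prop-2-yn-1-yl)cyclohex-2-en-1-one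
Product: 13 (5R,6S)-2,6-dimethyl-5-(2-methyloxiran-2-yl)-6-(prop-2-yn-1-yl)cyclohex-2-en-1-one (both epimers at the oxirane carbon)
Conditions: mCPBA (1.05 equiv), NaHCO3, CH2Cl2, 0 °C
Reagents that add atoms: mCPBA, OOC(=O)c1cccc(Cl)c1
Why: The electron-rich 1,1-disubstituted alkene is epoxidized much faster than the enone alkene or the alkyne (Prilezhaev epoxidation); both epimers are carried on because the oxirane carbon becomes a planar radical in step 9.

Step 8
Reactants: 13 (5R,6S)-2,6-dimethyl-5-(2-methyloxiran-2-yl)-6-(prop-2-yn-1-yl)cyclohex-2-en-1-one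
Product: 14 3-[(1S,6R)-1,3-dimethyl-6-(2-methyloxiran-2-yl)-2-oxocyclohex-3-en-1-yl]propanal
Conditions: [CpRu(MeCN)3]PF6 (5 mol %), 5,5′-bis(trifluoromethyl)-2,2′-bipyridine (5 mol %), NMP/H2O 4:1, 25 °C
Reagents that add atoms: water, O
Why: The ruthenium vinylidene formed from the terminal alkyne and [CpRu(MeCN)3]PF6 is attacked by water at the terminal carbon, giving the aldehyde and not the methyl ketone under neutral conditions that spare the oxirane and the enone (ruthenium-catalysed anti-Markovnikov alkyne hydration).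

Step 9
Reactants: 14 3-[(1S,6R)-1,3-dimethyl-6-(2-methyloxiran-2-yl)-2-oxocyclohex-3-en-1-yl]propanal
Product: 15 trans-fused enone diol: 3β-hydroxy-4α-(hydroxymethyl)-4β,8,10β-trimethyl-5α-H-decal-7-en-9-one
Conditions: Cp2TiCl2 (2.5 equiv), Zn dust, THF, 25 °C, 14 added slowly at high dilution; then 1 M HCl
Reagents that add atoms: none
Why: Cp2TiCl (trivalent titanium) transfers one electron to the oxirane, which opens to the tertiary C4 radical with C18 held as a titanium alkoxide; the radical adds to the titanium-bound C3 aldehyde, a second Cp2TiCl takes up the oxygen-centred radical, and acid releases the 1,3-diol. The closest known reaction type is the titanocene-mediated radical cyclization of epoxy aldehydes, ketones and nitriles. Ring A closes 6-exo-trig through a chair in which the C10 arm and the C5 radical carbon are both equatorial on ring B, as the trans relation from step 6 demands, so the ring fusion can only be trans. At C4 the bulky CH2O–Ti group takes the equatorial α site and CH3 the axial β site, because the alternative would put CH2O–Ti 1,3-diaxial to the C10 methyl; the oxirane configuration is lost in the planar radical, so both epimers of 14 converge. At C3 the titanium-bound oxygen sits equatorial in the same chair, which gives the 3β-alcohol. The step needs the 6-exo addition to outrun reduction or hydrogen loss of the tertiary radical, which slow trapping of tertiary radicals by Cp2TiCl and high dilution secure, while the conjugated C9 ketone is not reduced by Cp2TiCl and lies out of reach of C4.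

Step 10
Reactants: 15 trans-fused enone diol
Product: 16 tris-TBS silyl dienol ether: 3β-OTBS, 18-OTBS, 9-OTBS-6,8-diene
Conditions: TBSOTf (3.5 equiv), Et3N, CH2Cl2, 0→25 °C
Reagents that add atoms: tert-butyldimethylsilyl trifluoromethanesulfonate, CC(C)(C)[Si](C)(C)OS(=O)(=O)C(F)(F)F
Why: The silyl triflate with amine silylates both hydroxyls and, because the α′-carbon (C10) is quaternary, enolizes the enone through C6 to the linear silyl dienol ether (silylation and soft enolization).

Step 11
Reactants: 16 tris-TBS silyl dienol ether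
Product: 18 6α-hydroxy enone: 3β,18-bis-OTBS-6α-hydroxy-decal-7-en-9-one, via silyloxy epoxide 17 (not isolated)
Conditions: dimethyldioxirane, acetone/CH2Cl2, −78→−20 °C; then AcOH/THF/H2O, 0 °C
Reagents that add atoms: dimethyldioxirane, CC1(C)OO1
Why: Dimethyldioxirane epoxidizes the terminal C6=C7 bond of the silyl dienol ether on the α face, the β face being screened by the axial methyls on C4 and C10, and the silyloxy oxirane collapses in mild acid to the γ-hydroxy enone, which sets 6α-OH (vinylogous Rubottom oxidation).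

Step 12
Reactants: 18 6α-hydroxy enone
Product: 19 diene: 9-methylidene (C11) Δ7 compound with 6α-OH and 3β,18-bis-OTBS
Conditions: Cp2TiMe2 (3 equiv), toluene/THF, 65 °C, dark
Reagents that add atoms: dimethyltitanocene, C[Ti+2]C.c1cc[cH-]c1.c1cc[cH-]c1
Why: The titanium methylidene Cp2Ti=CH2 generated thermally adds to the carbonyl and cycloreverts to the alkene without base, so the γ-hydroxy enone is not isomerized and the hindered C9 carbonyl becomes the C9=C11 methylidene (Petasis methylenation).

Step 13
Reactants: 19 diene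
Product: 21 diol: 9β-(hydroxymethyl)-9α-H Δ7 compound with 6α-OH, via alkylborane 20 (not isolated)
Conditions: 9-BBN (3 equiv), THF, 0→50 °C; then NaOH, H2O2, 0 °C
Reagents that add atoms: hydrogen peroxide, OO
Why: 9-BBN adds to the less substituted C9=C11 bond of the diene with boron on C11 and hydrogen delivered to C9 from the α face, opposite to the axial C10 methyl, and oxidation with retention gives the primary alcohol, which sets C9 with 9α-H (hydroboration–oxidation).

Step 14
Reactants: 21 diol
Product: 23 triol: 6α,8α,11-trihydroxy compound with 8β-CH3, via hydroperoxide 22 (not isolated)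
Conditions: Mn(dpm)3 (10 mol %), PhSiH3, O2 (1 atm), i-PrOH/CH2Cl2, 0→25 °C; then PPh3
Reagents that add atoms: dioxygen, O=O
Why: Hydrogen atom transfer from the manganese hydride formed from Mn(dpm)3 and PhSiH3 to C7 gives the tertiary C8 radical, which takes up O2 from the α (equatorial) side because the β side is 1,3-diaxial to the C10 methyl, and PPh3 reduces the hydroperoxide, which sets 8α-OH and 8β-CH3 (Mukaiyama hydration).

Step 15
Reactants: 23 triol
Product: 24 aldehyde: 9β-formyl compound with 6α-OH and 8α-OH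
Conditions: TEMPO (20 mol %), PhI(OAc)2, CH2Cl2, 25 °C
Reagents that add atoms: none
Why: The oxoammonium salt formed from TEMPO oxidizes the unhindered primary alcohol much faster than the secondary and tertiary ones and stops at the aldehyde, whose formyl group is equatorial so that C9 has no drive to epimerize (TEMPO/PhI(OAc)2 oxidation).

Step 16
Reactants: 24 aldehyde
Product: 25 9β-vinyl compound with 6α-OH, 8α-OH and 3β,18-bis-OTBS
Conditions: Cp2TiMe2 (4 equiv), toluene/THF, 60 °C, dark
Reagents that add atoms: dimethyltitanocene, C[Ti+2]C.c1cc[cH-]c1.c1cc[cH-]c1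
Why: Base-free carbonyl methylenation turns the aldehyde into the vinyl group (C11=C12) without retro-aldol cleavage of the β-hydroxy aldehyde or epimerization at C9 (Petasis methylenation).

Step 17
Reactants: 25 9β-vinyl compound; 7 (S)-5-[(E)-3-iodobut-2-en-1-yl]-4-methylfuran-2(5H)-one
Product: 27 3,18-bis-O-TBS ether of the target, via alkylborane 26 (not isolated)
Conditions: 9-BBN (4 equiv), THF, 25 °C; then 7, Pd(dppf)Cl2 (10 mol %), AsPh3, aq. K3PO4, DMF, 25 °C
Reagents that add atoms: none
Why: Anti-Markovnikov hydroboration of the only alkene of 25 gives the primary alkylborane, whose borate transfers the alkyl group to the alkenylpalladium iodide formed from 7 with retention of the E geometry, and reductive elimination joins C12 to C13 under a mild phosphate base at 25 °C chosen to leave the butenolide stereocenter alone (B-alkyl Suzuki–Miyaura coupling).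

Step 18
Reactants: 27 3,18-bis-O-TBS ether of the target
Product: 28 CNP0307004.1
Conditions: HF·pyridine, THF/pyridine, 0→40 °C
Reagents that add atoms: none
Why: Fluoride cleaves the primary and the hindered secondary silyl ether, while the butenolide, the trisubstituted alkene and the tertiary alcohol should be stable to buffered HF (desilylation).

**Compound list**

1 | pent-3-yn-1-ol | CC#CCCO | starting material
2 | (E)-4-(chlorozirconocenyl)pent-3-en-1-ol, O-bound to a second Cp2ZrCl (cyclopentadienyl rings drawn σ-bonded) | C/C(=C\CCO[Zr](Cl)(C1C=CC=C1)C1C=CC=C1)[Zr](Cl)(C1C=CC=C1)C1C=CC=C1 | intermediate (not isolated)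
3 | (E)-4-iodopent-3-en-1-ol | C/C(I)=C\CCO | intermediate
4 | (E)-4-iodopent-3-enal | C/C(I)=C\CC=O | intermediate
5 | methyl (S,E)-4-hydroxy-7-iodooct-6-en-2-ynoate | COC(=O)C#C[C@@H](O)C/C=C(\C)I | intermediate
6 | methyl (S,2Z,6E)-4-hydroxy-7-iodo-3-methylocta-2,6-dienoate | COC(=O)/C=C(/C)[C@@H](O)C/C=C(\C)I | intermediate (not isolated)
7 | (S)-5-[(E)-3-iodobut-2-en-1-yl]-4-methylfuran-2(5H)-one | CC1=CC(=O)O[C@H]1C/C=C(\C)I | intermediate
8 | (R)-(−)-carvone | CC1=CC[C@H](CC1=O)C(C)=C | starting material
9 | lithium dienolate of 8 (O–Li, C1=C6 and C2=C3 of the cyclohexadiene) | CC1=CC[C@H](C=C1O[Li])C(C)=C | intermediate (not isolated)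
10 | (5R)-2,6-dimethyl-5-(prop-1-en-2-yl)cyclohex-2-en-1-one (both C6 epimers) | CC1=CC[C@H](C(C)C1=O)C(C)=C | intermediate
11 | lithium dienolate of 10 | CC1=CC[C@H](C(C)=C1O[Li])C(C)=C | intermediate (not isolated)
12 | (5S,6S)-2,6-dimethyl-5-(prop-1-en-2-yl)-6-(prop-2-yn-1-yl)cyclohex-2-en-1-one (propargyl trans, methyl cis to isopropenyl) | O=C1[C@@](C)(CC#C)[C@H](C(C)=C)CC=C1C | intermediate
13 | (5R,6S)-2,6-dimethyl-5-(2-methyloxiran-2-yl)-6-(prop-2-yn-1-yl)cyclohex-2-en-1-one (both epimers at the oxirane carbon) | O=C1[C@@](C)(CC#C)[C@H](C2(C)CO2)CC=C1C | intermediate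
14 | 3-[(1S,6R)-1,3-dimethyl-6-(2-methyloxiran-2-yl)-2-oxocyclohex-3-en-1-yl]propanal | O=C1[C@@](C)(CCC=O)[C@H](C2(C)CO2)CC=C1C | intermediate
15 | 3β-hydroxy-4α-(hydroxymethyl)-4β,8,10β-trimethyl-5α-H-decal-7-en-9-one (rings A/B trans) | O=C1[C@@]2(C)CC[C@H](O)[C@@](C)(CO)[C@@H]2CC=C1C | intermediate
16 | tris-TBS silyl dienol ether of 15 (3β-OTBS, 18-OTBS, 9-OTBS, C6=C7 and C8=C9) | CC1=C(O[Si](C)(C)C(C)(C)C)[C@@]2(C)CC[C@H](O[Si](C)(C)C(C)(C)C)[C@@](C)(CO[Si](C)(C)C(C)(C)C)[C@@H]2C=C1 | intermediate
17 | 6α,7α-epoxide of 16 (C8=C9 silyl enol ether kept) | CC1=C(O[Si](C)(C)C(C)(C)C)[C@@]2(C)CC[C@H](O[Si](C)(C)C(C)(C)C)[C@@](C)(CO[Si](C)(C)C(C)(C)C)[C@@H]2[C@H]3O[C@@H]13 | intermediate (not isolated)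
18 | 3β,18-bis-OTBS-6α-hydroxy-4β,8,10β-trimethyl-5α-H-decal-7-en-9-one | O=C1[C@@]2(C)CC[C@H](O[Si](C)(C)C(C)(C)C)[C@@](C)(CO[Si](C)(C)C(C)(C)C)[C@@H]2[C@@H](O)C=C1C | intermediate
19 | 9-methylidene Δ7 diene with 6α-OH and 3β,18-bis-OTBS | C=C1[C@@]2(C)CC[C@H](O[Si](C)(C)C(C)(C)C)[C@@](C)(CO[Si](C)(C)C(C)(C)C)[C@@H]2[C@@H](O)C=C1C | intermediate
20 | B-alkyl-9-BBN with boron on C11 (9α-H), Δ7, 6α-OH | C(B1C2CCCC1CCC2)[C@@H]1[C@@]2(C)CC[C@H](O[Si](C)(C)C(C)(C)C)[C@@](C)(CO[Si](C)(C)C(C)(C)C)[C@@H]2[C@@H](O)C=C1C | intermediate (not isolated)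
21 | 9β-(hydroxymethyl)-9α-H Δ7 compound with 6α-OH and 3β,18-bis-OTBS | OC[C@@H]1[C@@]2(C)CC[C@H](O[Si](C)(C)C(C)(C)C)[C@@](C)(CO[Si](C)(C)C(C)(C)C)[C@@H]2[C@@H](O)C=C1C | intermediate
22 | 8α-hydroperoxide (8β-CH3) with 6α-OH and 11-OH | OC[C@@H]1[C@@]2(C)CC[C@H](O[Si](C)(C)C(C)(C)C)[C@@](C)(CO[Si](C)(C)C(C)(C)C)[C@@H]2[C@@H](O)C[C@@]1(C)OO | intermediate (not isolated)
23 | 6α,8α,11-triol (8β-CH3) with 3β,18-bis-OTBS | OC[C@@H]1[C@@]2(C)CC[C@H](O[Si](C)(C)C(C)(C)C)[C@@](C)(CO[Si](C)(C)C(C)(C)C)[C@@H]2[C@@H](O)C[C@@]1(C)O | intermediate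
24 | 9β-formyl compound with 6α-OH, 8α-OH and 3β,18-bis-OTBS | O=C[C@@H]1[C@@]2(C)CC[C@H](O[Si](C)(C)C(C)(C)C)[C@@](C)(CO[Si](C)(C)C(C)(C)C)[C@@H]2[C@@H](O)C[C@@]1(C)O | intermediate
25 | 9β-vinyl compound with 6α-OH, 8α-OH and 3β,18-bis-OTBS | C=C[C@@H]1[C@@]2(C)CC[C@H](O[Si](C)(C)C(C)(C)C)[C@@](C)(CO[Si](C)(C)C(C)(C)C)[C@@H]2[C@@H](O)C[C@@]1(C)O | intermediate
26 | B-alkyl-9-BBN with boron on C12 | C(CB1C2CCCC1CCC2)[C@@H]1[C@@]2(C)CC[C@H](O[Si](C)(C)C(C)(C)C)[C@@](C)(CO[Si](C)(C)C(C)(C)C)[C@@H]2[C@@H](O)C[C@@]1(C)O | intermediate (not isolated)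
27 | 3,18-bis-O-TBS ether of the target | CC1=CC(=O)O[C@H]1C/C=C(\C)CC[C@@H]1[C@@]2(C)CC[C@H](O[Si](C)(C)C(C)(C)C)[C@@](C)(CO[Si](C)(C)C(C)(C)C)[C@@H]2[C@@H](O)C[C@@]1(C)O | intermediate
28 | CNP0307004.1 | CC1=CC(=O)O[C@H]1C/C=C(\C)CC[C@@H]1[C@@]2(C)CC[C@H](O)[C@@](C)(CO)[C@@H]2[C@@H](O)C[C@@]1(C)O | target

**Step count**

Total: 18 steps. Longest linear sequence: 14 steps (steps 5–18, from (R)-carvone); the butenolide arm takes 4 steps (steps 1–4).

**Steps most likely to fail**

Step 9. The tertiary C4 radical may be reduced or lose a hydrogen atom before it cyclizes, the addition to the aldehyde may revert, or facial control at C3 may be poor. The fallback sets out from 14 and moves the C3 stereocenter out of the radical step. Condensation of 14 with NH2OH·HCl/NaOAc gives the oxime F1, and dehydration with 1,1′-carbonyldiimidazole gives the nitrile F2. Treatment of F2 with Cp2TiCl (from Cp2TiCl2 and Zn) closes ring A by 6-exo-dig addition of the C4 radical to the nitrile; the iminyl radical does not revert, and acid work-up hydrolyses the titanium imide to the 3-keto-18-hydroxy compound F3. NaBH4 in MeOH/CH2Cl2 at −78 °C then reduces the saturated C3 ketone from the α face, in preference to the conjugated C9 ketone, and the route is rejoined at 15.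

Step 11. Oxygen transfer may go to the α-carbon (C8) of the dienol ether instead of the γ-carbon (C6), or face selectivity at C6 may be poor. The fallback sets out from 16 and separates regiochemistry from the oxidation. One equivalent of Bu4NF buffered with AcOH in THF at −78 °C cleaves only the silyl enol ether and protonates the dienolate at C8, giving the β,γ-unsaturated ketone F4 (both C8 epimers). mCPBA epoxidizes the isolated C6=C7 bond from the α face to the 6α,7α-epoxy ketone F5. A catalytic amount of DBU opens F5 by α-deprotonation and β-elimination, and the route is rejoined at 18.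

Step 14. Capture of O2 by the C8 radical may show poor face selectivity, or hydrogen atom transfer to the hindered trisubstituted alkene may be slow. The fallback sets out from 21 and uses hydroxyl direction instead of a free radical. VO(acac)2 with t-BuOOH epoxidizes C7=C8 syn to the allylic 6α-hydroxyl, giving the 7α,8α-epoxide F6. LiBHEt3 in THF delivers hydride to the secondary C7 and leaves the tertiary 8α-alcohol, and the route is rejoined at 23.

**Further compounds**

F1 | step 9 | 3-[(1S,6R)-1,3-dimethyl-6-(2-methyloxiran-2-yl)-2-oxocyclohex-3-en-1-yl]propanal oxime | O=C1[C@@](C)(CCC=NO)[C@H](C2(C)CO2)CC=C1C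
F2 | step 9 | 3-[(1S,6R)-1,3-dimethyl-6-(2-methyloxiran-2-yl)-2-oxocyclohex-3-en-1-yl]propanenitrile | O=C1[C@@](C)(CCC#N)[C@H](C2(C)CO2)CC=C1C
F3 | step 9 | 4α-(hydroxymethyl)-4β,8,10β-trimethyl-5α-H-decal-7-ene-3,9-dione | O=C1[C@@]2(C)CCC(=O)[C@@](C)(CO)[C@@H]2CC=C1C
F4 | step 11 | 3β,18-bis-OTBS-4β,8,10β-trimethyl-5α-H-decal-6-en-9-one (both C8 epimers) | O=C1[C@@]2(C)CC[C@H](O[Si](C)(C)C(C)(C)C)[C@@](C)(CO[Si](C)(C)C(C)(C)C)[C@@H]2C=CC1C
F5 | step 11 | 6α,7α-epoxide of F4 | O=C1[C@@]2(C)CC[C@H](O[Si](C)(C)C(C)(C)C)[C@@](C)(CO[Si](C)(C)C(C)(C)C)[C@@H]2[C@H]3O[C@H]3C1C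
F6 | step 14 | 7α,8α-epoxide of 21 | OC[C@@H]1[C@@]2(C)CC[C@H](O[Si](C)(C)C(C)(C)C)[C@@](C)(CO[Si](C)(C)C(C)(C)C)[C@@H]2[C@@H](O)[C@H]3O[C@@]13C
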